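**Plan**
- Retrosynthetic cuts, in order: the C1 ketone and the O13 acetyl group (late adjustments; C1 is carried as a silyl-protected carbinol); the ring bond C5–C6; the C2–C3 aldol bond; the C10=C14 methylene; the butenolide at C7–C8 and C11–C12 (carbomagnesiation/carboxylation of but-2-yne-1,4-diol).
- Enabling feature: C6 is the γ-carbon of the butenolide ring (O–C6–C7=C11–C12=O). Silylation turns this ring into an aromatic 2-silyloxyfuran, a dienolate that is nucleophilic at C6, and C5 is the terminus of a (Z)-alkenyl iodide. A Pd-mediated vinylogous alkenylation can therefore close the ten-membered carbocycle with no redox change at C6.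
- Forward order: butenolide ring first (step 1); side chain by methylenation and boron aldol (steps 2–6); ten-membered ring last (step 10); then desilylation, O13 acetylation and C1 oxidation.
- Stereochemistry: C3 from the reagent-controlled aldol; Z-C4=C5 from anti-carbomagnesiation/iodinolysis; C6 in the ring closure (chiral ligand on Pd); a temporary C1 carbinol from the Evans–Tishchenko step tells O1 from O3 and is oxidised at the end.
- Helpers: the furanolate silyl group (lost in step 10), TBS at O1 and O13 (removed in step 11), the C1–OH oxidation level (removed in step 13).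

Key step: step 10

Remark: atoms are numbered as in a germacranolide (C1 ketone, C3 and C13 acetoxy-bearing, C4=C5 ring alkene, C6 lactone carbinol, C7=C11 butenolide alkene, C10=C14 methylene). The reagent antipode written, (+)-Ipc2BCl, is assumed to be the one that delivers the stated face; the antipode of L* is chosen to set C6 as R.

Step 1
Reactants: 1 2-(3-chloropropyl)-2-methyl-1,3-dioxolane; 2 but-2-yne-1,4-diol
Product: 7 3-(hydroxymethyl)-4-(4-oxopentyl)furan-2(5H)-one, via Grignard reagent 3 (not isolated), via alkenylmagnesium chelate 4 (not isolated), via magnesium carboxylate 5 (not isolated), via ketal lactone 6 (not isolated)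
Conditions: 1, Mg, THF, reflux; add to 2 (pretreated with i-PrMgCl, 2 equiv, THF, 0 °C) and CuI (10 mol%), 0 °C → rt; CO2, 0 °C; 2 M HCl, THF, rt
Reagents that add atoms: carbon dioxide, O=C=O; water, O
Why: Cu-catalysed anti-carbomagnesiation of a propargylic alkoxide should add the alkyl group and Mg trans across the symmetrical alkyne with Mg held cis to one CH2O arm in a five-membered chelate, so that carboxylation with retention and acidification give the (Z)-γ-hydroxy acid, which lactonises while the dioxolane is hydrolysed; no stereocentre is formed.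

Step 2
Reactants: 7 3-(hydroxymethyl)-4-(4-oxopentyl)furan-2(5H)-one
Product: 9 3-(hydroxymethyl)-4-(3-methylidene-4-oxopentyl)furan-2(5H)-one, via Mannich base 8 (not isolated)
Conditions: (CH2O)n, N-methylanilinium trifluoroacetate, THF, reflux
Reagents that add atoms: formaldehyde (as paraformaldehyde), C=O
Why: Mannich-type α-methylenation under acidic amine-salt conditions, in which the more substituted enol (C10) should attack the iminium ion and β-elimination of N-methylaniline gives the exo-methylene ketone, leaving the methyl group free for the aldol.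

Step 3
Reactants: 9 3-(hydroxymethyl)-4-(3-methylidene-4-oxopentyl)furan-2(5H)-one
Product: 10 3-{[(tert-butyldimethylsilyl)oxy]methyl}-4-(3-methylidene-4-oxopentyl)furan-2(5H)-one
Conditions: TBSOTf, 2,6-lutidine, CH2Cl2, −78 °C
Reagents that add atoms: tert-butyldimethylsilyl triflate, CC(C)(C)[Si](C)(C)OS(=O)(=O)C(F)(F)F
Why: Silyl ether formation at the primary alcohol with a silyl triflate and a hindered non-nucleophilic base at low temperature, which should leave the Michael-accepting enone and the methyl ketone untouched.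

Step 4
Reactants: 11 prop-2-yn-1-ol
Product: 13 (2Z)-3-iodo-2-methylprop-2-en-1-ol, via alkenylmagnesium chelate 12 (not isolated)
Conditions: MeMgBr (2.2 equiv), CuI (10 mol%), Et2O/THF, −10 °C → rt; I2, −78 → 0 °C
Reagents that add atoms: methylmagnesium bromide, C[Mg]Br; iodine, II
Why: Cu-catalysed anti-carbomagnesiation of the propargylic alkoxide places methyl on C2 and Mg on C3 cis to the alkoxide arm (chelate), and iodinolysis with retention fixes the Z geometry of the future C4=C5 bond.

Step 5
Reactants: 13 (2Z)-3-iodo-2-methylprop-2-en-1-ol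
Product: 14 (2Z)-3-iodo-2-methylprop-2-enal
Conditions: MnO2, CH2Cl2, rt, dark
Reagents that add atoms: none
Why: Allylic oxidation with MnO2 under neutral conditions in the dark, which should give the enal without Z→E isomerisation or loss of iodine.

Step 6
Reactants: 10 3-{[(tert-butyldimethylsilyl)oxy]methyl}-4-(3-methylidene-4-oxopentyl)furan-2(5H)-one; 14 (2Z)-3-iodo-2-methylprop-2-enal
Product: 16 3-{[(tert-butyldimethylsilyl)oxy]methyl}-4-[(6S,7Z)-6-hydroxy-8-iodo-7-methyl-3-methylidene-4-oxooct-7-en-1-yl]furan-2(5H)-one, via enol borinate 15 (not isolated)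
Conditions: (+)-Ipc2BCl, Et3N, Et2O, 0 °C; 14, −78 → −20 °C; H2O2, pH 7 buffer, MeOH, 0 °C
Reagents that add atoms: none
Why: Ipc2BCl-mediated boron aldol reaction, in which the ketone is enolised at its only enolisable α-position (the methyl group) and the chiral Ipc ligands should steer the enolate to the Si face of the enal in a cyclic transition state, setting C3 as S by reagent control with 1,2-addition only.

Step 7
Reactants: 16 3-{[(tert-butyldimethylsilyl)oxy]methyl}-4-[(6S,7Z)-6-hydroxy-8-iodo-7-methyl-3-methylidene-4-oxooct-7-en-1-yl]furan-2(5H)-one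
Product: 18 (1Z,3S,5S)-8-[4-({[tert-butyldimethylsilyl]oxy}methyl)-5-oxo-2,5-dihydrofuran-3-yl]-5-hydroxy-1-iodo-2-methyl-6-methylideneoct-1-en-3-yl acetate, via hemiacetal 17 (not isolated)
Conditions: MeCHO (10 equiv), SmI2 (30 mol%), THF, −10 °C
Reagents that add atoms: acetaldehyde, CC=O
Why: Evans–Tishchenko reduction, in which the Sm(III)-bound hemiacetal delivers hydride intramolecularly to the C1 ketone through a six-membered chair, which should give the 1,3-anti carbinol (1S, a temporary centre) and leave the acetyl group on O3, so that the C3 acetate is installed and the two oxygens are differentiated in one step.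

Step 8
Reactants: 18 (1Z,3S,5S)-8-[4-({[tert-butyldimethylsilyl]oxy}methyl)-5-oxo-2,5-dihydrofuran-3-yl]-5-hydroxy-1-iodo-2-methyl-6-methylideneoct-1-en-3-yl acetate
Product: 19 (1Z,3S,5S)-5-[(tert-butyldimethylsilyl)oxy]-8-[4-({[tert-butyldimethylsilyl]oxy}methyl)-5-oxo-2,5-dihydrofuran-3-yl]-1-iodo-2-methyl-6-methylideneoct-1-en-3-yl acetate
Conditions: TBSOTf, 2,6-lutidine, CH2Cl2, −78 °C
Reagents that add atoms: tert-butyldimethylsilyl triflate, CC(C)(C)[Si](C)(C)OS(=O)(=O)C(F)(F)F
Why: Silyl ether formation at the C1 allylic alcohol, a temporary group that keeps C1 non-enolisable and masks the base-sensitive β-acetoxy enone until the end.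

Step 9
Reactants: 19 (1Z,3S,5S)-5-[(tert-butyldimethylsilyl)oxy]-8-[4-({[tert-butyldimethylsilyl]oxy}methyl)-5-oxo-2,5-dihydrofuran-3-yl]-1-iodo-2-methyl-6-methylideneoct-1-en-3-yl acetate
Product: 20 (1Z,3S,5S)-5-[(tert-butyldimethylsilyl)oxy]-8-[5-[(tert-butyldimethylsilyl)oxy]-4-({[tert-butyldimethylsilyl]oxy}methyl)furan-3-yl]-1-iodo-2-methyl-6-methylideneoct-1-en-3-yl acetate
Conditions: TBSOTf, Et3N, CH2Cl2, 0 °C
Reagents that add atoms: tert-butyldimethylsilyl triflate, CC(C)(C)[Si](C)(C)OS(=O)(=O)C(F)(F)F
Why: Soft enolisation of the butenolide (O-silylation of the lactone carbonyl, then γ-deprotonation at C6 by Et3N) should give the aromatic 2-silyloxyfuran, the activating device for the ring closure, while the acetate, the silyl ethers and the stereocentres are not involved.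

Step 10
Reactants: 20 (1Z,3S,5S)-5-[(tert-butyldimethylsilyl)oxy]-8-[5-[(tert-butyldimethylsilyl)oxy]-4-({[tert-butyldimethylsilyl]oxy}methyl)furan-3-yl]-1-iodo-2-methyl-6-methylideneoct-1-en-3-yl acetate
Product: 23 (7S,9S,10Z,11aR)-7-[(tert-butyldimethylsilyl)oxy]-3-({[tert-butyldimethylsilyl]oxy}methyl)-10-methyl-6-methylidene-2-oxo-2,4,5,6,7,8,9,11a-octahydrocyclodeca[b]furan-9-yl acetate, via alkenylpalladium iodide 21 (not isolated), via palladacycle 22 (not isolated)
Conditions: Pd2(dba)3 (5 mol%), L* (chiral biaryl monophosphine, 12 mol%, using the enantiomer that gives the 11aR lactone), ZnF2 (0.6 equiv), DMF/toluene, 40 °C, 20 added by syringe pump (final 1 mM)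
Reagents that add atoms: none
Why: Proposed new method: Pd(0) should insert into the C5–I bond of the (Z)-alkenyl iodide with retention, ZnF2 should release the zinc furanolate (the aromatic dienolate of the butenolide) from the silyl ether, and transmetalation followed by C–C reductive elimination should join C5 to C6 and return the conjugated butenolide with loss of the silyl group. The closest known reaction types are the Pd-catalysed γ-arylation of butenolide dienolates, the ZnF2-promoted Pd coupling of silicon and zinc enolates with aryl and alkenyl halides, and the intramolecular Pd coupling of ketone enolates with alkenyl iodides in small rings; new here are the vinylogous alkenylation and the medium ring. The ten-membered carbocycle is closed by reductive elimination from an eleven-membered palladacycle (C5–Pd–C6), a ring contraction with loss of Pd in which the Z-alkene, the flat furan and the C10 methylene limit transannular strain, and no other ring is formed. C6 is the only new stereocentre: bonding has to occur on the Re face of the furan carbon, and this is assigned to the chiral monophosphine on Pd (ligand control, by analogy with enantioselective Pd arylations of silyl ketene acetals that give tertiary centres), with the C3 and C1 centres acting only through the conformation of the tether. The step needs γ- over α-coupling, which the fully substituted C11 and the regained conjugation secure; retention of the Z geometry, which oxidative addition and reductive elimination guarantee; and C–I over allylic C–OAc activation, which the much faster insertion into the alkenyl iodide secures. The weakly basic ZnF2 and high dilution should suppress intermolecular proton transfer to the acidic C6–H of the product, so that C6 is not epimerised and oligomers are avoided.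

Step 11
Reactants: 23 (7S,9S,10Z,11aR)-7-[(tert-butyldimethylsilyl)oxy]-3-({[tert-butyldimethylsilyl]oxy}methyl)-10-methyl-6-methylidene-2-oxo-2,4,5,6,7,8,9,11a-octahydrocyclodeca[b]furan-9-yl acetate
Product: 24 (7S,9S,10Z,11aR)-7-hydroxy-3-(hydroxymethyl)-10-methyl-6-methylidene-2-oxo-2,4,5,6,7,8,9,11a-octahydrocyclodeca[b]furan-9-yl acetate
Conditions: HF·pyridine, pyridine, THF, 0 °C → rt
Reagents that add atoms: none
Why: Fluoride-mediated desilylation under buffered acidic conditions should cleave both TBS ethers without acetate migration or epimerisation at C6.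

Step 12
Reactants: 24 (7S,9S,10Z,11aR)-7-hydroxy-3-(hydroxymethyl)-10-methyl-6-methylidene-2-oxo-2,4,5,6,7,8,9,11a-octahydrocyclodeca[b]furan-9-yl acetate
Product: 25 [(7S,9S,10Z,11aR)-9-acetoxy-7-hydroxy-10-methyl-6-methylidene-2-oxo-2,4,5,6,7,8,9,11a-octahydrocyclodeca[b]furan-3-yl]methyl acetate
Conditions: AcCl (1.1 equiv), 2,4,6-collidine, CH2Cl2, −78 °C
Reagents that add atoms: acetyl chloride, CC(Cl)=O
Why: Kinetically selective acylation of the primary allylic alcohol over the more hindered secondary one with an acid chloride and a hindered pyridine base at low temperature.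

Step 13
Reactants: 25 [(7S,9S,10Z,11aR)-9-acetoxy-7-hydroxy-10-methyl-6-methylidene-2-oxo-2,4,5,6,7,8,9,11a-octahydrocyclodeca[b]furan-3-yl]methyl acetate
Product: 26 [(9S,10Z,11aR)-9-acetoxy-10-methyl-6-methylidene-2,7-dioxo-2,4,5,6,7,8,9,11a-octahydrocyclodeca[b]furan-3-yl]methyl acetate (target, CNP0272505.1)
Conditions: Dess–Martin periodinane, CH2Cl2, 0 °C → rt
Reagents that add atoms: none
Why: Dess–Martin oxidation of the secondary allylic alcohol under neutral conditions removes the temporary C1 centre and should give the α-methylene ketone without β-elimination of the C3 acetate or epimerisation at C3 and C6.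

**Compound list**
1 | 2-(3-chloropropyl)-2-methyl-1,3-dioxolane | CC1(CCCCl)OCCO1 | starting material
2 | but-2-yne-1,4-diol | OCC#CCO | starting material
3 | [3-(2-methyl-1,3-dioxolan-2-yl)propyl]magnesium chloride | CC1(CCC[Mg]Cl)OCCO1 | intermediate
4 | 3-[(chloromagnesiooxy)methyl]-4-[3-(2-methyl-1,3-dioxolan-2-yl)propyl]-2,5-dihydro-1,2-oxamagnesole (chelated alkenylmagnesium) | CC1(CCCC2=C(CO[Mg]Cl)[Mg]OC2)OCCO1 | intermediate
5 | tris(chloromagnesium) salt of (2Z)-4-hydroxy-2-(hydroxymethyl)-3-[3-(2-methyl-1,3-dioxolan-2-yl)propyl]but-2-enoic acid | CC1(CCC/C(CO[Mg]Cl)=C(/C(=O)O[Mg]Cl)CO[Mg]Cl)OCCO1 | intermediate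
6 | 3-(hydroxymethyl)-4-[3-(2-methyl-1,3-dioxolan-2-yl)propyl]furan-2(5H)-one | CC1(CCCC2=C(CO)C(=O)OC2)OCCO1 | intermediate
7 | 3-(hydroxymethyl)-4-(4-oxopentyl)furan-2(5H)-one | CC(=O)CCCC1=C(CO)C(=O)OC1 | intermediate
8 | 3-(hydroxymethyl)-4-{3-[(N-methylanilino)methyl]-4-oxopentyl}furan-2(5H)-one (Mannich base, racemic) | CC(=O)C(CN(C)c1ccccc1)CCC1=C(CO)C(=O)OC1 | intermediate
9 | 3-(hydroxymethyl)-4-(3-methylidene-4-oxopentyl)furan-2(5H)-one | CC(=O)C(=C)CCC1=C(CO)C(=O)OC1 | intermediate
10 | 3-{[(tert-butyldimethylsilyl)oxy]methyl}-4-(3-methylidene-4-oxopentyl)furan-2(5H)-one | CC(=O)C(=C)CCC1=C(CO[Si](C)(C)C(C)(C)C)C(=O)OC1 | intermediate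
11 | prop-2-yn-1-ol | C#CCO | starting material
12 | 4-methyl-2,5-dihydro-1,2-oxamagnesole (chelated (Z)-alkenylmagnesium alkoxide) | CC1=C[Mg]OC1 | intermediate
13 | (2Z)-3-iodo-2-methylprop-2-en-1-ol | OC/C(C)=C\I | intermediate
14 | (2Z)-3-iodo-2-methylprop-2-enal | O=C/C(C)=C\I | intermediate
15 | enol diisopinocampheylborinate of 10 (boron on the C1 enol oxygen, Ipc groups from (−)-α-pinene) | C=C(OB([C@H]1C[C@H]2C[C@@H]([C@@H]1C)C2(C)C)[C@H]1C[C@H]2C[C@@H]([C@@H]1C)C2(C)C)C(=C)CCC1=C(CO[Si](C)(C)C(C)(C)C)C(=O)OC1 | intermediate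
16 | 3-{[(tert-butyldimethylsilyl)oxy]methyl}-4-[(6S,7Z)-6-hydroxy-8-iodo-7-methyl-3-methylidene-4-oxooct-7-en-1-yl]furan-2(5H)-one | I/C=C(/C)[C@@H](O)CC(=O)C(=C)CCC1=C(CO[Si](C)(C)C(C)(C)C)C(=O)OC1 | intermediate
17 | acetaldehyde hemiacetal of 16 at O3 (1-hydroxyethyl ether, hemiacetal carbon unassigned) | I/C=C(/C)[C@@H](OC(C)O)CC(=O)C(=C)CCC1=C(CO[Si](C)(C)C(C)(C)C)C(=O)OC1 | intermediate
18 | (1Z,3S,5S)-8-[4-({[tert-butyldimethylsilyl]oxy}methyl)-5-oxo-2,5-dihydrofuran-3-yl]-5-hydroxy-1-iodo-2-methyl-6-methylideneoct-1-en-3-yl acetate | I/C=C(/C)[C@@H](OC(C)=O)C[C@H](O)C(=C)CCC1=C(CO[Si](C)(C)C(C)(C)C)C(=O)OC1 | intermediate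
19 | (1Z,3S,5S)-5-[(tert-butyldimethylsilyl)oxy]-8-[4-({[tert-butyldimethylsilyl]oxy}methyl)-5-oxo-2,5-dihydrofuran-3-yl]-1-iodo-2-methyl-6-methylideneoct-1-en-3-yl acetate | I/C=C(/C)[C@@H](OC(C)=O)C[C@H](O[Si](C)(C)C(C)(C)C)C(=C)CCC1=C(CO[Si](C)(C)C(C)(C)C)C(=O)OC1 | intermediate
20 | (1Z,3S,5S)-5-[(tert-butyldimethylsilyl)oxy]-8-[5-[(tert-butyldimethylsilyl)oxy]-4-({[tert-butyldimethylsilyl]oxy}methyl)furan-3-yl]-1-iodo-2-methyl-6-methylideneoct-1-en-3-yl acetate | I/C=C(/C)[C@@H](OC(C)=O)C[C@H](O[Si](C)(C)C(C)(C)C)C(=C)CCc1coc(O[Si](C)(C)C(C)(C)C)c1CO[Si](C)(C)C(C)(C)C | intermediate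
21 | (Z)-alkenylpalladium(II) iodide from 20 (Pd on C5, phosphine omitted) | I[Pd]/C=C(/C)[C@@H](OC(C)=O)C[C@H](O[Si](C)(C)C(C)(C)C)C(=C)CCc1coc(O[Si](C)(C)C(C)(C)C)c1CO[Si](C)(C)C(C)(C)C | intermediate
22 | eleven-membered palladacycle (Pd bridging C5 and C6 of the butenolide, phosphine omitted) | C=C1CCC2=C(CO[Si](C)(C)C(C)(C)C)C(=O)O[C@@H]2[Pd]/C=C(/C)[C@@H](OC(C)=O)C[C@@H]1O[Si](C)(C)C(C)(C)C | intermediate
23 | (7S,9S,10Z,11aR)-7-[(tert-butyldimethylsilyl)oxy]-3-({[tert-butyldimethylsilyl]oxy}methyl)-10-methyl-6-methylidene-2-oxo-2,4,5,6,7,8,9,11a-octahydrocyclodeca[b]furan-9-yl acetate | C=C1CCC2=C(CO[Si](C)(C)C(C)(C)C)C(=O)O[C@@H]2/C=C(/C)[C@@H](OC(C)=O)C[C@@H]1O[Si](C)(C)C(C)(C)C | intermediate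
24 | (7S,9S,10Z,11aR)-7-hydroxy-3-(hydroxymethyl)-10-methyl-6-methylidene-2-oxo-2,4,5,6,7,8,9,11a-octahydrocyclodeca[b]furan-9-yl acetate | C=C1CCC2=C(CO)C(=O)O[C@@H]2/C=C(/C)[C@@H](OC(C)=O)C[C@@H]1O | intermediate
25 | [(7S,9S,10Z,11aR)-9-acetoxy-7-hydroxy-10-methyl-6-methylidene-2-oxo-2,4,5,6,7,8,9,11a-octahydrocyclodeca[b]furan-3-yl]methyl acetate | C=C1CCC2=C(COC(C)=O)C(=O)O[C@@H]2/C=C(/C)[C@@H](OC(C)=O)C[C@@H]1O | intermediate
26 | [(9S,10Z,11aR)-9-acetoxy-10-methyl-6-methylidene-2,7-dioxo-2,4,5,6,7,8,9,11a-octahydrocyclodeca[b]furan-3-yl]methyl acetate | C=C1CCC2=C(COC(C)=O)C(=O)O[C@@H]2/C=C(/C)[C@@H](OC(C)=O)CC1=O | target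

**Totals**
Total step count: 13. Longest linear sequence: 11 steps (1, 2, 3, 6, 7, 8, 9, 10, 11, 12, 13).

**Steps most likely to fail**

1. Step 10 (Proposed new method). Transmetalation and reductive elimination in the eleven-membered palladacycle may be slower than protodesilylation of the furanolate, oligomerisation, or Pd(0) ionisation of the allylic C–O bonds of the product, and the facial selectivity at C6 may be poor. The fallback uses known chemistry, sets out from 20 and returns at 23. Oxidation of 20 with dimethyldioxirane (acetone, −78 °C) would open the silyloxyfuran to the tert-butyldimethylsilyl (2Z,7S,9S,10Z)-9-acetoxy-7-[(tert-butyldimethylsilyl)oxy]-2-({[tert-butyldimethylsilyl]oxy}methyl)-3-formyl-11-iodo-10-methyl-6-methylideneundeca-2,10-dienoate F1. An intramolecular Nozaki–Hiyama–Kishi reaction of F1 (CrCl2, catalytic NiCl2, chiral oxazoline–sulfonamide ligand, high dilution) would proceed through the alkenylchromium(III) species F2 and add C5 to the Re face of the C6 aldehyde. The resulting alkoxide would lactonise onto the cis silyl ester to give 23.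

2. Step 1. Carbometalation of the internal alkyne bis-alkoxide may be sluggish, and the alkenylmagnesium may undergo β-elimination to an allenol or be carboxylated incompletely. The fallback sets out from Grignard reagent 3 and returns at 6, which is then isolated and hydrolysed to 7 with aqueous HCl. Transmetalation of 3 with ZnCl2 would give [3-(2-methyl-1,3-dioxolan-2-yl)propyl]zinc chloride F3. Negishi coupling of F3 with commercial 3,4-dibromofuran-2(5H)-one (O=C1OCC(Br)=C1Br), whose C4 bromide reacts first, would give 3-bromo-4-[3-(2-methyl-1,3-dioxolan-2-yl)propyl]furan-2(5H)-one F4. Stille coupling of F4 with (tributylstannyl)methanol would install the hydroxymethyl group and give 6.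

3. Step 7. Reduction or conjugate addition at the exo-methylene ketone may compete with the intramolecular hydride transfer, and the acetyl group may migrate between O3 and O1. The fallback sets out from 16 and returns at 18. Acetylation of 16 (Ac2O, pyridine, 0 °C) would give (1Z,3S)-8-[4-({[tert-butyldimethylsilyl]oxy}methyl)-5-oxo-2,5-dihydrofuran-3-yl]-1-iodo-2-methyl-6-methylidene-5-oxooct-1-en-3-yl acetate F5. Corey–Bakshi–Shibata reduction of F5 ((R)-Me-CBS catalyst, catecholborane, toluene, −78 °C), with the α-branched alkenyl group as the large substituent, would set 1S under reagent control and give 18.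

Further compounds
F1 | step 10 | tert-butyldimethylsilyl (2Z,7S,9S,10Z)-9-acetoxy-7-[(tert-butyldimethylsilyl)oxy]-2-({[tert-butyldimethylsilyl]oxy}methyl)-3-formyl-11-iodo-10-methyl-6-methylideneundeca-2,10-dienoate | I/C=C(/C)[C@@H](OC(C)=O)C[C@H](O[Si](C)(C)C(C)(C)C)C(=C)CC/C(C=O)=C(\CO[Si](C)(C)C(C)(C)C)C(=O)O[Si](C)(C)C(C)(C)C
F2 | step 10 | (Z)-alkenylchromium(III) dichloride derived from F1 (Cr on C5) | Cl[Cr](Cl)/C=C(/C)[C@@H](OC(C)=O)C[C@H](O[Si](C)(C)C(C)(C)C)C(=C)CC/C(C=O)=C(\CO[Si](C)(C)C(C)(C)C)C(=O)O[Si](C)(C)C(C)(C)C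
F3 | step 1 | [3-(2-methyl-1,3-dioxolan-2-yl)propyl]zinc chloride | CC1(CCC[Zn]Cl)OCCO1
F4 | step 1 | 3-bromo-4-[3-(2-methyl-1,3-dioxolan-2-yl)propyl]furan-2(5H)-one | CC1(CCCC2=C(Br)C(=O)OC2)OCCO1
F5 | step 7 | (1Z,3S)-8-[4-({[tert-butyldimethylsilyl]oxy}methyl)-5-oxo-2,5-dihydrofuran-3-yl]-1-iodo-2-methyl-6-methylidene-5-oxooct-1-en-3-yl acetate | I/C=C(/C)[C@@H](OC(C)=O)CC(=O)C(=C)CCC1=C(CO[Si](C)(C)C(C)(C)C)C(=O)OC1
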